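**Assumption:** the HWE phosphonate (step 3), the bis(oxazoline) ligand (step 4) and quinidine (step 9) are used as purchased reagents. Sense-of-induction assignments for steps 4 and 9 rest on published models for closely related substrates, not on this exact substrate.

## Retrosynthetic overview

1. Target 24 ⇐ 22 ⇐ 20: the last two operations only unmask the CO2H (imide hydrolysis) and the 5-OH (chelation-controlled O-demethylation).
2. The chromanone ring is the only ring made and is closed last, by a quinidine-catalysed cis-selective oxa-Michael addition of o-hydroxyaryl tigloyl ketone 19. Its aryl–acyl bond comes from a photo-Fries shift of aryl tiglate 16.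
3. 16 ⇐ ortho-C-prenylation and O-tigloylation of the locally symmetric phenol 11 ⇐ Ir C–H borylation/oxidation of 9 (third ring oxygen).
4. Key disconnection: not the aryl–C3 bond but the C3–C4 bond of the octanoyl chain. An enantioselective conjugate addition of a pentyl radical to cinnamoyl imide 6 sets the benzylic centre in the C–C bond-forming step.
5. 6 ⇐ HWE ⇐ aldehyde 5 ⇐ ortho-lithiation of 1,3-dimethoxybenzene 2 ⇐ resorcinol 1 (benzene ring bought).

## Route

Step 1
Reactants: 1 resorcinol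
Product: 2 1,3-dimethoxybenzene
Conditions: Me2SO4 (2.5 equiv), K2CO3, acetone, reflux
Reagents that add atoms: dimethyl sulfate, COS(=O)(=O)OC
Why: Williamson-type double O-methylation (SN2 on dimethyl sulfate) gives the bis-ether whose two methoxy groups direct the next lithiation.

Step 2
Reactants: 2 1,3-dimethoxybenzene
Product: 5 2,6-dimethoxybenzaldehyde, via 2,6-dimethoxyphenyllithium 3 (not isolated), via lithium hemiaminal alkoxide 4 (not isolated)
Conditions: n-BuLi, THF, 0 °C to rt; DMF, 0 °C; 1 M HCl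
Reagents that add atoms: N,N-dimethylformamide, CN(C)C=O; n-butyllithium, [Li]CCCC (Li only in 3 and 4)
Why: Directed ortho-metalation occurs at C2 between the two methoxy groups, and formylation of the aryllithium with DMF followed by hydrolysis of the hemiaminal gives the aldehyde.

Step 3
Reactants: 5 2,6-dimethoxybenzaldehyde
Product: 6 3-[(2E)-3-(2,6-dimethoxyphenyl)prop-2-enoyl]-1,3-oxazolidin-2-one
Conditions: (EtO)2P(O)CH2C(O)-oxazolidinone, LiCl, i-Pr2NEt, MeCN, rt
Reagents that add atoms: diethyl [2-oxo-2-(2-oxo-1,3-oxazolidin-3-yl)ethyl]phosphonate, CCOP(=O)(OCC)CC(=O)N1CCOC1=O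
Why: Masamune–Roush Horner–Wadsworth–Emmons olefination gives the E-cinnamoyl imide, the two-point-binding acceptor that the chiral Lewis acid of the next step needs.

Step 4 (key step)
Reactants: 6 3-[(2E)-3-(2,6-dimethoxyphenyl)prop-2-enoyl]-1,3-oxazolidin-2-one; 7 1-iodopentane
Product: 9 3-[(3R)-3-(2,6-dimethoxyphenyl)octanoyl]-1,3-oxazolidin-2-one, via pentyl radical 8 (not isolated)
Conditions: MgI2 (1.0 equiv), cyclopropylidene-bis(indeno-oxazoline) ligand (1.05 equiv, antipode that leaves the Cβ-Re face open), 7 (5 equiv), Bu3SnH (2 equiv), Et3B (0.5 equiv)/O2, CH2Cl2, −78 °C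
Reagents that add atoms: none
Why: This is a chiral-Lewis-acid-mediated enantioselective radical conjugate addition (Sibi-type Giese reaction) in which Bu3Sn• abstracts iodine from 7, the nucleophilic pentyl radical 8 adds to the β-carbon of the Mg-chelated s-cis imide on the face left open by the C2-symmetric ligand (Re face, giving 3R), and H-transfer from Bu3SnH closes the chain, so the C3–C4 bond and the benzylic stereocentre are made together.

Step 5
Reactants: 9 3-[(3R)-3-(2,6-dimethoxyphenyl)octanoyl]-1,3-oxazolidin-2-one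
Product: 11 3-[(3R)-3-(4-hydroxy-2,6-dimethoxyphenyl)octanoyl]-1,3-oxazolidin-2-one, via aryl pinacol boronate 10 (not isolated)
Conditions: [Ir(OMe)(cod)]2 (1.5 mol %), dtbpy (3 mol %), B2pin2, THF, 80 °C; then Oxone, acetone/H2O, rt
Reagents that add atoms: potassium peroxymonosulfate (Oxone), [K+].[O-]S(=O)(=O)OO; bis(pinacolato)diboron, CC1(C)OB(OC1(C)C)B1OC(C)(C)C(C)(C)O1 (Bpin only in 10)
Why: Sterically controlled Ir-catalysed C–H borylation takes the only ring C–H without an ortho substituent (para to the side chain), and one-pot oxidation of the C–B bond gives the phenol without touching the imide or the stereocentre.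

Step 6
Reactants: 11 3-[(3R)-3-(4-hydroxy-2,6-dimethoxyphenyl)octanoyl]-1,3-oxazolidin-2-one; 12 1-bromo-3-methylbut-2-ene (prenyl bromide)
Product: 14 3-{(3R)-3-[4-hydroxy-2,6-dimethoxy-3-(3-methylbut-2-en-1-yl)phenyl]octanoyl}-1,3-oxazolidin-2-one, via sodium phenoxide 13 (not isolated)
Conditions: NaH (1.0 equiv), toluene, 0 °C; 12 (1.1 equiv), rt
Reagents that add atoms: sodium hydride, [Na+].[H-] (Na only in 13)
Why: Ortho-C-alkylation of the tight sodium phenoxide ion pair in a non-polar solvent (phenoxide C-prenylation) gives one regioisomer because the two ortho positions are equivalent by rotation about the aryl–C3 bond, and one equivalent of base leaves the far less acidic imide α-CH2 alone.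

Step 7
Reactants: 14 3-{(3R)-3-[4-hydroxy-2,6-dimethoxy-3-(3-methylbut-2-en-1-yl)phenyl]octanoyl}-1,3-oxazolidin-2-one; 15 (2E)-2-methylbut-2-enoyl chloride (tigloyl chloride)
Product: 16 3,5-dimethoxy-2-(3-methylbut-2-en-1-yl)-4-[(3R)-1-oxo-1-(2-oxo-1,3-oxazolidin-3-yl)octan-3-yl]phenyl (2E)-2-methylbut-2-enoate
Conditions: Et3N, DMAP (cat.), CH2Cl2, 0 °C
Reagents that add atoms: none
Why: DMAP-catalysed O-acylation (esterification) of the phenol attaches the tigloyl group to oxygen with its E geometry intact, ready to be shifted to carbon.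

Step 8
Reactants: 16 3,5-dimethoxy-2-(3-methylbut-2-en-1-yl)-4-[(3R)-1-oxo-1-(2-oxo-1,3-oxazolidin-3-yl)octan-3-yl]phenyl (2E)-2-methylbut-2-enoate
Product: 19 3-{(3R)-3-[4-hydroxy-2,6-dimethoxy-3-[(2E)-2-methylbut-2-enoyl]-5-(3-methylbut-2-en-1-yl)phenyl]octanoyl}-1,3-oxazolidin-2-one, via aryloxyl radical 17 (not isolated), via tigloyl radical 18 (not isolated)
Conditions: hν (254 nm, quartz), degassed MeCN, rt, partial conversion (recovered 14 re-acylated)
Reagents that add atoms: none
Why: In this photo-Fries rearrangement, homolysis of the ArO–CO bond gives a caged aryloxyl/acyl radical pair that recombines at the only free ortho carbon (the other ortho and the para positions are substituted) and tautomerises to the chelated o-hydroxyaryl enone, so the last aryl–C bond is made without the Lewis acid that would cyclise the o-prenylphenol to a chroman.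

Step 9
Reactants: 19 3-{(3R)-3-[4-hydroxy-2,6-dimethoxy-3-[(2E)-2-methylbut-2-enoyl]-5-(3-methylbut-2-en-1-yl)phenyl]octanoyl}-1,3-oxazolidin-2-one
Product: 20 3-{(3R)-3-[(2S,3R)-5,7-dimethoxy-2,3-dimethyl-8-(3-methylbut-2-en-1-yl)-4-oxo-3,4-dihydro-2H-chromen-6-yl]octanoyl}-1,3-oxazolidin-2-one
Conditions: quinidine (20 mol %), chlorobenzene, rt
Reagents that add atoms: none
Why: In this cinchona-alkaloid-catalysed asymmetric intramolecular oxa-Michael addition the quinuclidine nitrogen activates the only free phenol, the catalyst controls the face of C–O bond formation at C2 (2S with quinidine, the pseudo-enantiomer of the quinine that gives the 2R ring), and kinetic protonation of the resulting enol anti to the 2-methyl group gives the cis (3R) isomer.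

Step 10
Reactants: 20 3-{(3R)-3-[(2S,3R)-5,7-dimethoxy-2,3-dimethyl-8-(3-methylbut-2-en-1-yl)-4-oxo-3,4-dihydro-2H-chromen-6-yl]octanoyl}-1,3-oxazolidin-2-one
Product: 22 3-{(3R)-3-[(2S,3R)-5-hydroxy-7-methoxy-2,3-dimethyl-8-(3-methylbut-2-en-1-yl)-4-oxo-3,4-dihydro-2H-chromen-6-yl]octanoyl}-1,3-oxazolidin-2-one, via aryloxydichloroborane 21 (not isolated)
Conditions: BCl3 (3 equiv), CH2Cl2, −78 to −20 °C; H2O
Reagents that add atoms: boron trichloride, ClB(Cl)Cl (B and Cl only in 21)
Why: In this chelation-controlled Lewis-acid O-demethylation, BCl3 bound to the C4 carbonyl cleaves only the peri 5-OMe (the 7-OMe has no neighbouring carbonyl), and at low temperature without base neither the prenyl group (no free ortho OH) nor the enolisable cis C3 centre is affected.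

Step 11
Reactants: 22 3-{(3R)-3-[(2S,3R)-5-hydroxy-7-methoxy-2,3-dimethyl-8-(3-methylbut-2-en-1-yl)-4-oxo-3,4-dihydro-2H-chromen-6-yl]octanoyl}-1,3-oxazolidin-2-one
Product: 24 (3R)-3-[(2S,3R)-5-hydroxy-7-methoxy-2,3-dimethyl-8-(3-methylbut-2-en-1-yl)-4-oxo-3,4-dihydro-2H-chromen-6-yl]octanoic acid, via lithium percarboxylate 23 (not isolated)
Conditions: LiOH·H2O (2.5 equiv), 30% H2O2 (4 equiv), THF/H2O 3:1, 0 °C, 45 min; Na2SO3; 1 M HCl to pH 3, 0 °C
Reagents that add atoms: hydrogen peroxide, OO (as LiOOH, supplies the acid OH oxygen); lithium hydroxide, [Li+].[OH-] (Li only in 23)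
Why: Lithium hydroperoxide cleaves the N-acyloxazolidinone at the exocyclic carbonyl within minutes at 0 °C (the percarboxylate is reduced by sulfite), while the 5-phenoxide formed under these conditions deactivates the C4 ketone towards enolisation and peroxide attack, so the cis-2,3 centres are kept.

## Compound list

1 | resorcinol | Oc1cccc(O)c1 | starting material
2 | 1,3-dimethoxybenzene | COc1cccc(OC)c1 | intermediate
3 | 2,6-dimethoxyphenyllithium | [Li]c1c(OC)cccc1OC | intermediate
4 | lithium (2,6-dimethoxyphenyl)(dimethylamino)methanolate | [Li+].CN(C)C([O-])c1c(OC)cccc1OC | intermediate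
5 | 2,6-dimethoxybenzaldehyde | O=Cc1c(OC)cccc1OC | intermediate
6 | 3-[(2E)-3-(2,6-dimethoxyphenyl)prop-2-enoyl]-1,3-oxazolidin-2-one | COc1cccc(OC)c1/C=C/C(=O)N1CCOC1=O | intermediate
7 | 1-iodopentane | CCCCCI | starting material
8 | pentyl radical | [CH2]CCCC | intermediate
9 | 3-[(3R)-3-(2,6-dimethoxyphenyl)octanoyl]-1,3-oxazolidin-2-one | CCCCC[C@H](CC(=O)N1CCOC1=O)c1c(OC)cccc1OC | intermediate
10 | 3-{(3R)-3-[2,6-dimethoxy-4-(4,4,5,5-tetramethyl-1,3,2-dioxaborolan-2-yl)phenyl]octanoyl}-1,3-oxazolidin-2-one | CCCCC[C@H](CC(=O)N1CCOC1=O)c1c(OC)cc(B2OC(C)(C)C(C)(C)O2)cc1OC | intermediate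
11 | 3-[(3R)-3-(4-hydroxy-2,6-dimethoxyphenyl)octanoyl]-1,3-oxazolidin-2-one | CCCCC[C@H](CC(=O)N1CCOC1=O)c1c(OC)cc(O)cc1OC | intermediate
12 | 1-bromo-3-methylbut-2-ene | CC(C)=CCBr | starting material
13 | sodium 3,5-dimethoxy-4-[(3R)-1-oxo-1-(2-oxo-1,3-oxazolidin-3-yl)octan-3-yl]phenolate | [Na+].CCCCC[C@H](CC(=O)N1CCOC1=O)c1c(OC)cc([O-])cc1OC | intermediate
14 | 3-{(3R)-3-[4-hydroxy-2,6-dimethoxy-3-(3-methylbut-2-en-1-yl)phenyl]octanoyl}-1,3-oxazolidin-2-one | CCCCC[C@H](CC(=O)N1CCOC1=O)c1c(OC)cc(O)c(CC=C(C)C)c1OC | intermediate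
15 | (2E)-2-methylbut-2-enoyl chloride | C/C=C(\C)C(=O)Cl | starting material
16 | 3,5-dimethoxy-2-(3-methylbut-2-en-1-yl)-4-[(3R)-1-oxo-1-(2-oxo-1,3-oxazolidin-3-yl)octan-3-yl]phenyl (2E)-2-methylbut-2-enoate | CCCCC[C@H](CC(=O)N1CCOC1=O)c1c(OC)cc(OC(=O)/C(C)=C/C)c(CC=C(C)C)c1OC | intermediate
17 | 3,5-dimethoxy-2-(3-methylbut-2-en-1-yl)-4-[(3R)-1-oxo-1-(2-oxo-1,3-oxazolidin-3-yl)octan-3-yl]phenoxyl radical | CCCCC[C@H](CC(=O)N1CCOC1=O)c1c(OC)cc([O])c(CC=C(C)C)c1OC | intermediate
18 | (2E)-2-methylbut-2-enoyl (tigloyl) radical | C/C=C(\C)[C]=O | intermediate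
19 | 3-{(3R)-3-[4-hydroxy-2,6-dimethoxy-3-[(2E)-2-methylbut-2-enoyl]-5-(3-methylbut-2-en-1-yl)phenyl]octanoyl}-1,3-oxazolidin-2-one | CCCCC[C@H](CC(=O)N1CCOC1=O)c1c(OC)c(C(=O)/C(C)=C/C)c(O)c(CC=C(C)C)c1OC | intermediate
20 | 3-{(3R)-3-[(2S,3R)-5,7-dimethoxy-2,3-dimethyl-8-(3-methylbut-2-en-1-yl)-4-oxo-3,4-dihydro-2H-chromen-6-yl]octanoyl}-1,3-oxazolidin-2-one | CCCCC[C@H](CC(=O)N1CCOC1=O)c1c(OC)c2c(c(CC=C(C)C)c1OC)O[C@@H](C)[C@@H](C)C2=O | intermediate
21 | 5-O-dichloroboryl derivative of 22 (aryloxydichloroborane) | CCCCC[C@H](CC(=O)N1CCOC1=O)c1c(OB(Cl)Cl)c2c(c(CC=C(C)C)c1OC)O[C@@H](C)[C@@H](C)C2=O | intermediate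
22 | 3-{(3R)-3-[(2S,3R)-5-hydroxy-7-methoxy-2,3-dimethyl-8-(3-methylbut-2-en-1-yl)-4-oxo-3,4-dihydro-2H-chromen-6-yl]octanoyl}-1,3-oxazolidin-2-one | CCCCC[C@H](CC(=O)N1CCOC1=O)c1c(O)c2c(c(CC=C(C)C)c1OC)O[C@@H](C)[C@@H](C)C2=O | intermediate
23 | lithium (3R)-3-[(2S,3R)-5-hydroxy-7-methoxy-2,3-dimethyl-8-(3-methylbut-2-en-1-yl)-4-oxo-3,4-dihydro-2H-chromen-6-yl]octaneperoxoate | [Li+].CCCCC[C@H](CC(=O)O[O-])c1c(O)c2c(c(CC=C(C)C)c1OC)O[C@@H](C)[C@@H](C)C2=O | intermediate
24 | (3R)-3-[(2S,3R)-5-hydroxy-7-methoxy-2,3-dimethyl-8-(3-methylbut-2-en-1-yl)-4-oxo-3,4-dihydro-2H-chromen-6-yl]octanoic acid | CCCCC[C@H](CC(=O)O)c1c(O)c2c(c(CC=C(C)C)c1OC)O[C@@H](C)[C@@H](C)C2=O | target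

## Step count and risks

Total step count: 11. Longest linear sequence: 11 (fully linear from resorcinol; 7, 12 and 15 are bought).

The three steps most likely to fail:

**Step 4 (key radical addition).** The best-precedented cases use secondary or tertiary radicals and unhindered cinnamoyl imides. Here the radical is primary and the β-aryl group carries two ortho methoxy groups, so the ee may be lower and the addition slower. Side products to expect are the ethyl adduct from Et3B and pentane from premature reduction of 8. Any minor 3S material is removed after step 9, where it becomes a separable diastereomer. The fallback is polar and auxiliary-controlled; it sets out from aldehyde 5 and comes back at 9. HWE olefination of 5 with diethyl {2-oxo-2-[(4R)-2-oxo-4-phenyl-1,3-oxazolidin-3-yl]ethyl}phosphonate (LiCl, i-Pr2NEt) gives (4R)-3-[(2E)-3-(2,6-dimethoxyphenyl)prop-2-enoyl]-4-phenyl-1,3-oxazolidin-2-one F1. Pentylmagnesium bromide with CuBr·SMe2 (THF, −40 °C) then adds to the Cβ-Re face of the Mg-chelated s-cis imide, anti to the phenyl group, giving (4R)-3-[(3R)-3-(2,6-dimethoxyphenyl)octanoyl]-4-phenyl-1,3-oxazolidin-2-one F2, with the minor diastereomer removed by crystallisation. LiOH/H2O2 releases (3R)-3-(2,6-dimethoxyphenyl)octanoic acid F3, and pivaloyl chloride/Et3N followed by oxazolidin-2-one/LiCl re-forms 9.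

**Step 8 (photo-Fries).** Yields are usually moderate. The tigloyl group can isomerise E/Z under irradiation, some ester is lost by cage escape back to phenol 14, and the product enone could photocyclise to racemic chromanone. The fallback builds the ketone by C–H chemistry instead of an O-to-C acyl shift; it sets out from 14 and comes back at 19. Magnesium-mediated ortho-formylation (MgCl2, Et3N, paraformaldehyde, MeCN, 70 °C) at the single free position next to the OH gives 3-{(3R)-3-[3-formyl-4-hydroxy-2,6-dimethoxy-5-(3-methylbut-2-en-1-yl)phenyl]octanoyl}-1,3-oxazolidin-2-one F4. Rhodium-catalysed, phenol-chelation-assisted hydroacylation of but-2-yne ([RhCl(cod)]2, dppf, toluene, 80 °C, no added base) then adds the aldehyde C–H syn across the alkyne and gives the E-enone 19.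

**Step 9 (asymmetric oxa-Michael).** The precedent is on tigloyl phenols of a different substitution pattern, so both the cis/trans ratio and the ee are uncertain here; the sense of induction (quinidine for 2S) should be confirmed on a model first. The fallback separates ring closure from stereocontrol; it sets out from 19 and comes back at 20. Et3N in CH2Cl2 cyclises 19 to the chromanone as a mixture of 2,3-diastereomers F5. IBX (DMSO, 70 °C) dehydrogenates this to 3-{(3R)-3-[5,7-dimethoxy-2,3-dimethyl-8-(3-methylbut-2-en-1-yl)-4-oxo-4H-chromen-6-yl]octanoyl}-1,3-oxazolidin-2-one F6. CuH-catalysed asymmetric conjugate reduction (Cu(OAc)2, the DTBM-SEGPHOS antipode that sets 2S, (EtO)2MeSiH, t-BuOH, toluene, 0 °C) sets C2, and kinetic protonation of the enolate anti to the 2-methyl group sets the cis C3 centre, giving 20.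

## Further compounds

F1 | step 4 | (4R)-3-[(2E)-3-(2,6-dimethoxyphenyl)prop-2-enoyl]-4-phenyl-1,3-oxazolidin-2-one | COc1cccc(OC)c1/C=C/C(=O)N1[C@H](c2ccccc2)COC1=O
F2 | step 4 | (4R)-3-[(3R)-3-(2,6-dimethoxyphenyl)octanoyl]-4-phenyl-1,3-oxazolidin-2-one | CCCCC[C@H](CC(=O)N1[C@H](c2ccccc2)COC1=O)c1c(OC)cccc1OC
F3 | step 4 | (3R)-3-(2,6-dimethoxyphenyl)octanoic acid | CCCCC[C@H](CC(=O)O)c1c(OC)cccc1OC
F4 | step 8 | 3-{(3R)-3-[3-formyl-4-hydroxy-2,6-dimethoxy-5-(3-methylbut-2-en-1-yl)phenyl]octanoyl}-1,3-oxazolidin-2-one | CCCCC[C@H](CC(=O)N1CCOC1=O)c1c(OC)c(C=O)c(O)c(CC=C(C)C)c1OC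
F5 | step 9 | 3-{(3R)-3-[5,7-dimethoxy-2,3-dimethyl-8-(3-methylbut-2-en-1-yl)-4-oxo-3,4-dihydro-2H-chromen-6-yl]octanoyl}-1,3-oxazolidin-2-one, mixture of C2/C3 diastereomers | CCCCC[C@H](CC(=O)N1CCOC1=O)c1c(OC)c2c(c(CC=C(C)C)c1OC)OC(C)C(C)C2=O
F6 | step 9 | 3-{(3R)-3-[5,7-dimethoxy-2,3-dimethyl-8-(3-methylbut-2-en-1-yl)-4-oxo-4H-chromen-6-yl]octanoyl}-1,3-oxazolidin-2-one | CCCCC[C@H](CC(=O)N1CCOC1=O)c1c(OC)c2c(c(CC=C(C)C)c1OC)OC(C)=C(C)C2=O
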